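Coupling takes time, and during that time the partner can also decompose by itself, so ask first how far the partner can carry the starting material.

| flask | starting material | partner | remark | time |
|---|---|---|---|---|
| violet | 30 mM | 50 mM | run made earlier |  |
| flask | 20 mM | 50.0 mM |  | 10 min |

violet run (percent of the starting material charged)

| time / s | mono adduct / % | starting material / % |
|---|---|---|
| 10.0 | 37.9 | 53.5 |
| 15.0 | 47.8 | 43.1 |
| 30.0 | 59.1 | 27.9 |
| 60.0 | 60.7 | 19.4 |

(each reading ± 0.5 percentage points)

- what may be going on: mono adduct <-> isomer of the product; starting material + partner -> mono adduct; partner + mono adduct <-> double product; partner -> decomposed reagent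

- when, up to 10 min, the flask holds most mono adduct
- the amount of mono adduct, in percent of the starting material charged, at that time
- earliest time at which at least nineteen twentieths of that best amount are there, in min
- latest time at which they still are, in min

1. **End state.** Suppose the partner decays in these two ways, and none stays bound in the double product at the end. Then c(partner) at the start equals the c(starting material) consumed plus κ·ln(c(starting material) at the start / at the end). κ is the decomposition constant over the coupling constant. It is the c(starting material) at which both routes use partner equally, and κ/c(starting material) is a selectivity factor. Call the converted fraction the reach.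

2. **What must be known well.** My assumption is that best mono adduct equals the highest violet reading times the ratio of reaches, flask over violet. That reading enters directly, with its scatter of 0.5 percentage points. κ shifts it as well: at zero the estimate is 60.7%, and with κ as large as 30 mM it is about 66.6%. So κ has to be read from the run.

3. **The number.** In the violet run, the logarithmic fall of starting material slows from 0.0625 s⁻¹ to 0.0121 s⁻¹. This slope follows c(partner), and the balance at both windows gives, as a reading, κ = 13.5 mM.

4. **My estimate.** Starting material left by the balance is about 15.7% for violet and about 9.33% for the flask, so my estimate of best is 65.3%. This gives no times.

5. **The forecast.** It says 64% at 0.75 min, lower than mine, with the window from 0.48 min to 1.25 min: “Mono adduct reaches about 61% at 30 s, peaks near 64% at 45 s, then drains into isomer”.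

The flask gives 65.3% at 0.791 min, with the window from 0.489 min to 1.25 min.

    mono adduct ⇌ isomer of the product (K = 4.80, k = 0.00620 s⁻¹)
    starting material + partner → mono adduct (k = 1.70 M⁻¹ s⁻¹)
    partner + mono adduct ⇌ double product (K = 5.50 M⁻¹, k = 4.60 M⁻¹ s⁻¹)
    partner → decomposed reagent (k = 0.0200 s⁻¹)

The flask ends with 6.94% of its starting material left. Now raise the partner to 85 mM, keeping the same κ. The balance leaves 0.799% of the starting material, and the neighbouring flask holds 0.40%. The reach ratio then puts best mono adduct at 71.4%, and that flask gives 70.7%.

The runs were computed from invented constants, and the scatter is random.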